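The numbers of this flask are those of an exercise; the rest is arithmetic.

The easy step came first: X.L breaks into L and J with a half-life of 1.5 min, while Z takes 3.4 h to give L, so I let X.L follow the catalyst supply without lag.

    X + L → X.L (k1 = 450 L mol⁻¹ h⁻¹)
    X.L → L + J (k2 = 27.0 h⁻¹)
    X + Q → X.Q (k3 = 31.3 L mol⁻¹ h⁻¹)
    Z → L (k4 = 0.206 h⁻¹)
    J ⇌ E (K5 = 12, k5 = 0.0926 h⁻¹)

| setting | Sunday's | Tuesday's | Wednesday's |
|---|---|---|---|
| X | 0.050 M | 0.050 M (fed, over 8.00 h) | 0.050 M |
| Q | 0.0100 M | 0.0100 M | 0.0100 M |
| Z | 0.75 mM | 0.75 mM | 0.75 mM |
| time | 8.0 h | 8.0 h |  |
| remark | a closed flask charged with all of it at once and left for 8.0 h | all but X at the start; X goes in evenly over 8.00 h, the run ends at 8.0 h | one stirred flow tank at steady state, fed with the mixture as stated, mean residence time 8.0 h |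

- the set-up with the highest amount of J at the outlet or at the end, in percent of the X put in ("none" if the first two lie within 2 percentage points) (Sunday's / Tuesday's / Wednesday's / none)
- amount of J at the outlet or at the end, in percent of the X put in, Sunday's
- amount of J at the outlet or at the end, in percent of the X put in, Tuesday's
- amount of J at the outlet or at the end, in percent of the X put in, Wednesday's

- the stated concentrations are those of everything mixed, before any reaction; amounts are the same in each set-up
- the feed brings no volume worth counting
- run time (Sunday's): 8.0 h

I ran Sunday's flask in slow motion. In the first instants X reacts with Q, and L has still to come from Z. With X in excess, Q is pseudo-first-order with a half-life of 0.443 h, shorter than that of Z, so I took its charge off X at once and reckoned with 40.0 mM.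

In the middle the catalyst, L and X.L together, grows along a rising curve, which I replaced by its mean over the run, 0.382 mM. The share of it standing as X.L is c̄X/(K + c̄X), where c̄X is the mean X the catalyst meets and K, the breakdown constant over the binding constant, is 60.0 mM. The breakdown constant times mean catalyst times time I call the turnover budget, 82.6 mM: the X that the mean catalyst could turn if it stood wholly as X.L. The amount made is P, the budget times that share.

Towards the end J leaks to E. The return constant, 0.00772 h⁻¹, is smaller than the forward one, so I kept the forward step and weighted each hour's output by its survival, which leaves 0.771 as J.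

For Sunday's, c̄X is the midpoint of start and end. For Tuesday's I took X and catalyst both as ramps, so c̄X is 0.667 of the end value, and I kept the same charge off X and the same survival as for Sunday's. For Wednesday's, c̄X is the outlet value, the tank holds 0.467 mM of catalyst, and the balance on E leaves 0.589 as J.

| Flask | Budget | Made, P | J, of X put in |
|---|---|---|---|
| Sunday's | 82.6 mM | 25.7 mM | 39.7 % |
| Tuesday's | 82.6 mM | 16.9 mM | 26.0 % |
| Wednesday's | 101 mM | 22.6 mM | 26.7 % |

My choice was Sunday's.

The forecast also chose Sunday's, with 36.9 %, 28 % and 27.6 % for Sunday's, Tuesday's and Wednesday's, noting that “Q wastes X, and J drains reversibly to E”. It put Tuesday's above Wednesday's, where I had Wednesday's above Tuesday's.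

The simulation gave Sunday's, with 37.0 %, 28.1 % and 27.6 %.

At 4.71 h Sunday's flask made J 4.14 times as fast as it used it up, and at the end J and E together stood for 29.9 % of the budget. The neighbour of Sunday's charged with 0.20 M of X has the same budget, and the midpoint rule gives P = 60.1 mM, so I reckoned J at 23.1 % of its X. The computed flask held 23.0 % of its X as J, a lower percentage than Sunday's.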